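**Retrosynthetic overview**
- The strategy rests on the cyclopentane ring (C1, C2, C3, C3a, C8a) in which the C3a tertiary hydroxyl is cis to the C3 isopropyl group and to the C8a methyl. This is the pattern a ketone–ene reaction of a prenyl group leaves, so the C3–C3a bond is disconnected.
- Endgame from the ene product: isopropenyl to isopropyl, C8 ketone reduced under direction of the C3a hydroxyl and esterified, C1 silyl ether turned into the ketone.
- The ene precursor is a 2-(1-silyloxy-4-methylpent-3-enyl)-2,5-dimethylcyclohept-4-ene-1,3-dione. Its quaternary carbon comes from a Mukaiyama aldol of a cycloheptadienyl silyl ether with 4-methylpent-3-enal, steered by a temporary silyloxy stereocentre at the future C3a.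
- Ring order: the seven-membered ring is closed first by ring-closing metathesis of an Evans-aldol-derived dienone; the five-membered ring is closed second, in the key step.

Key step: step 12

Remark: bicyclic compounds carry the azulene numbering of the target; the silyloxy carbon becomes the C1 ketone in the last step, so its configuration (drawn as the open transition state of step 8 should give it) does not bear on the target.

Step 1
Reactants: 1 (4S)-4-benzyl-3-propanoyl-1,3-oxazolidin-2-one; 2 4-methylpent-4-enal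
Product: 4 (4S)-4-benzyl-3-[(2S,3R)-3-hydroxy-2,6-dimethylhept-6-enoyl]-1,3-oxazolidin-2-one, via dibutylboron enolate 3 (not isolated)
Conditions: Bu2BOTf, iPr2NEt, CH2Cl2, 0 °C; 2, −78 → 0 °C; H2O2, MeOH, pH 7 buffer
Reagents that add atoms: none
Why: Evans syn-aldol, in which the Z-boron enolate adds through a Zimmerman–Traxler chair with one face blocked by the benzyl group of the auxiliary, setting the carbinol carbon as R (the future C3a oxygen stereocentre that later steers the quaternary carbon) and the methyl-bearing carbon as S (erased in step 6).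

Step 2
Reactants: 4 (4S)-4-benzyl-3-[(2S,3R)-3-hydroxy-2,6-dimethylhept-6-enoyl]-1,3-oxazolidin-2-one
Product: 5 (2S,3R)-3-hydroxy-N-methoxy-N,2,6-trimethylhept-6-enamide
Conditions: MeONHMe·HCl, AlMe3, CH2Cl2, −20 → 0 °C
Reagents that add atoms: N,O-dimethylhydroxylamine hydrochloride, CNOC.Cl
Why: Weinreb transamidation by the aluminium amide, assisted by the free β-hydroxyl, opens the imide at the exocyclic carbonyl, releases the auxiliary and leaves both stereocentres untouched.

Step 3
Reactants: 5 (2S,3R)-3-hydroxy-N-methoxy-N,2,6-trimethylhept-6-enamide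
Product: 6 (2S,3R)-N-methoxy-N,2,6-trimethyl-3-(triethylsilyloxy)hept-6-enamide
Conditions: Et3SiCl, imidazole, DMF, 0 °C → rt
Reagents that add atoms: chlorotriethylsilane, CC[Si](Cl)(CC)CC
Why: Routine silylation gives a triethylsilyl ether that survives the organometallic, metathesis and Lewis acid steps and can later be removed beside a tert-butyldimethylsilyl ether.

Step 4
Reactants: 6 (2S,3R)-N-methoxy-N,2,6-trimethyl-3-(triethylsilyloxy)hept-6-enamide
Product: 8 (4S,5R)-4,8-dimethyl-5-(triethylsilyloxy)nona-1,8-dien-3-one, via magnesium hemiaminal alkoxide 7 (not isolated)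
Conditions: CH2=CHMgBr, THF, −78 → 0 °C; inverse quench into cold aq. citric acid
Reagents that add atoms: vinylmagnesium bromide, C=C[Mg]Br
Why: Weinreb ketone synthesis, in which the chelated tetrahedral adduct holds until the quench so that one vinyl group is delivered, and the acidic inverse quench protonates the released amine before it can add to the vinyl ketone.

Step 5
Reactants: 8 (4S,5R)-4,8-dimethyl-5-(triethylsilyloxy)nona-1,8-dien-3-one
Product: 9 (6R,7S)-3,7-dimethyl-6-(triethylsilyloxy)cyclohept-2-en-1-one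
Conditions: second-generation Grubbs catalyst RuCl2(=CHPh)(PCy3)(H2IMes) (5 mol%), CH2Cl2 (5 mM), 40 °C
Reagents that add atoms: none
Why: Ring-closing metathesis of the vinyl ketone with the 1,1-disubstituted olefin closes the seven-membered ring as the trisubstituted enone with loss of ethene, and no stereocentre is involved.

Step 6
Reactants: 9 (6R,7S)-3,7-dimethyl-6-(triethylsilyloxy)cyclohept-2-en-1-one
Product: 11 (7R)-1,4-dimethyl-7-(triethylsilyloxy)-2-(trimethylsilyloxy)cyclohepta-1,3-diene, via lithium dienolate 10 (not isolated)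
Conditions: LiN(iPr)2, THF, −78 °C; Me3SiCl, Et3N, −78 → 0 °C; pentane, filtration
Reagents that add atoms: chlorotrimethylsilane, C[Si](C)(C)Cl
Why: Kinetic deprotonation at C7, the only sp3 carbon α to the enone carbonyl, gives the cross-conjugated dienolate, which is O-silylated to the 2-silyloxy-1,3-diene; the C7 stereocentre is erased on purpose and the silyloxy-bearing carbon is kept.

Step 7
Reactants: 12 4-methylpent-3-en-1-ol
Product: 13 4-methylpent-3-enal
Conditions: Dess–Martin periodinane, NaHCO3, CH2Cl2, 0 °C; used at once as a cold solution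
Reagents that add atoms: none
Why: Buffered Dess–Martin oxidation gives the β,γ-unsaturated aldehyde without the acid or base that would move the double bond into conjugation.

Step 8
Reactants: 11 (7R)-1,4-dimethyl-7-(triethylsilyloxy)-2-(trimethylsilyloxy)cyclohepta-1,3-diene; 13 4-methylpent-3-enal
Product: 14 (6R,7S)-7-[(1S)-1-hydroxy-4-methylpent-3-en-1-yl]-3,7-dimethyl-6-(triethylsilyloxy)cyclohept-2-en-1-one
Conditions: BF3·OEt2 (1.1 equiv), CH2Cl2, −78 °C; aq. NaHCO3
Reagents that add atoms: none
Why: Mukaiyama aldol addition through an open transition state at the tetrasubstituted enol ether carbon, where allylic 1,2-strain with the methyl on that carbon holds the neighbouring triethylsilyloxy group pseudo-axial so that the aldehyde enters anti to it and sets the quaternary carbon (future C8a), while the antiperiplanar arrangement with the aldehyde chain next to the small methyl should give the S carbinol.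

Step 9
Reactants: 14 (6R,7S)-7-[(1S)-1-hydroxy-4-methylpent-3-en-1-yl]-3,7-dimethyl-6-(triethylsilyloxy)cyclohept-2-en-1-one
Product: 15 (6R,7R)-7-[(1S)-1-(tert-butyldimethylsilyloxy)-4-methylpent-3-en-1-yl]-3,7-dimethyl-6-(triethylsilyloxy)cyclohept-2-en-1-one
Conditions: tBuMe2SiOTf, 2,6-lutidine, CH2Cl2, −78 → 0 °C
Reagents that add atoms: tert-butyldimethylsilyl trifluoromethanesulfonate, CC(C)(C)[Si](C)(C)OS(=O)(=O)C(F)(F)F
Why: Silyl triflate with a hindered pyridine base silylates the neopentyl-type secondary alcohol without a base strong enough to trigger retro-aldol cleavage.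

Step 10
Reactants: 15 (6R,7R)-7-[(1S)-1-(tert-butyldimethylsilyloxy)-4-methylpent-3-en-1-yl]-3,7-dimethyl-6-(triethylsilyloxy)cyclohept-2-en-1-one
Product: 16 (6R,7R)-7-[(1S)-1-(tert-butyldimethylsilyloxy)-4-methylpent-3-en-1-yl]-6-hydroxy-3,7-dimethylcyclohept-2-en-1-one
Conditions: PPTS (cat.), MeOH/CH2Cl2, 0 °C
Reagents that add atoms: none
Why: Acid-catalysed methanolysis removes the triethylsilyl ether, which is far more labile than the tert-butyldimethylsilyl ether, and frees the ring hydroxyl alone.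

Step 11
Reactants: 16 (6R,7R)-7-[(1S)-1-(tert-butyldimethylsilyloxy)-4-methylpent-3-en-1-yl]-6-hydroxy-3,7-dimethylcyclohept-2-en-1-one
Product: 17 (2S)-2-[(1S)-1-(tert-butyldimethylsilyloxy)-4-methylpent-3-en-1-yl]-2,5-dimethylcyclohept-4-ene-1,3-dione
Conditions: Dess–Martin periodinane, NaHCO3, CH2Cl2, rt
Reagents that add atoms: none
Why: Dess–Martin oxidation under buffered, non-nucleophilic conditions gives the saturated ketone of the 2,2-disubstituted 1,3-dione without retro-Claisen cleavage, so the relay stereocentre is spent and the quaternary carbon stays as set.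

Step 12
Reactants: 17 (2S)-2-[(1S)-1-(tert-butyldimethylsilyloxy)-4-methylpent-3-en-1-yl]-2,5-dimethylcyclohept-4-ene-1,3-dione
Product: 19 (1S,3R,3aS,8aS)-1-(tert-butyldimethylsilyloxy)-3a-hydroxy-6,8a-dimethyl-3-(prop-1-en-2-yl)-2,3,3a,4,5,8a-hexahydroazulen-8(1H)-one, via chloromethylaluminium alkoxide 18 (not isolated)
Conditions: Me2AlCl (2.5 equiv), CH2Cl2, −78 → 0 °C; aq. sodium potassium tartrate
Reagents that add atoms: none
Why: Me2AlCl activates the saturated C3a carbonyl, the olefinic CH of the prenyl group (C3) bonds to it while a hydrogen of an allylic methyl passes to oxygen through a six-centre array, and the aluminium-bound alcohol then loses methane to give alkoxide 18, which keeps the medium free of protic acid. The closest known reaction type is the Lewis-acid-promoted intramolecular carbonyl-ene cyclisation of 6-methylhept-5-enyl aldehydes and ketones to 2-isopropenylcyclopentanols. The cyclopentane (C1, C2, C3, C3a, C8a) closes in the 5-exo-trig mode with respect to the C3a carbonyl. At C3a the tether on C8a can reach the carbonyl only from its own face, so the hydroxyl ends up cis to the C8a methyl and the rings are cis-fused; at C3 the concerted hydrogen transfer needs the isopropylidene end over the carbonyl oxygen, which puts isopropenyl cis to the new hydroxyl. The step needs chemoselectivity between the two carbonyls on C8a: with both complexed, the conjugated C8 ketone, which draws electron density from the C6=C7 olefin, is the weaker enophile and the saturated C3a ketone reacts.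

Step 13
Reactants: 19 (1S,3R,3aS,8aS)-1-(tert-butyldimethylsilyloxy)-3a-hydroxy-6,8a-dimethyl-3-(prop-1-en-2-yl)-2,3,3a,4,5,8a-hexahydroazulen-8(1H)-one
Product: 20 (1S,3R,3aS,8aS)-1-(tert-butyldimethylsilyloxy)-3a-hydroxy-6,8a-dimethyl-3-(propan-2-yl)-2,3,3a,4,5,8a-hexahydroazulen-8(1H)-one
Conditions: H2 (1 atm), RhCl(PPh3)3 (10 mol%), benzene/EtOH, rt
Reagents that add atoms: none
Why: Homogeneous hydrogenation with RhCl(PPh3)3 reduces the unhindered 1,1-disubstituted isopropenyl olefin much faster than the trisubstituted conjugated C6=C7 olefin, as in the selective reduction of the isopropenyl group of carvone, and C3 is not touched.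

Step 14
Reactants: 20 (1S,3R,3aS,8aS)-1-(tert-butyldimethylsilyloxy)-3a-hydroxy-6,8a-dimethyl-3-(propan-2-yl)-2,3,3a,4,5,8a-hexahydroazulen-8(1H)-one
Product: 22 (1S,3R,3aS,8R,8aS)-1-(tert-butyldimethylsilyloxy)-6,8a-dimethyl-3-(propan-2-yl)-1,2,3,3a,4,5,8,8a-octahydroazulene-3a,8-diol, via alkoxyborohydride 21 (not isolated)
Conditions: Me4NBH(OAc)3, MeCN/AcOH, −30 → 0 °C; aq. sodium potassium tartrate
Reagents that add atoms: none
Why: Saksena–Evans hydroxyl-directed reduction, in which the C3a hydroxyl exchanges onto boron and delivers hydride to the C8 carbonyl from its own face, so the new hydroxyl is trans to the C3a hydroxyl (8R, the 1,3-anti diol) and the enone is reduced 1,2.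

Step 15
Reactants: 22 (1S,3R,3aS,8R,8aS)-1-(tert-butyldimethylsilyloxy)-6,8a-dimethyl-3-(propan-2-yl)-1,2,3,3a,4,5,8,8a-octahydroazulene-3a,8-diol; 23 4-methoxybenzoyl chloride
Product: 24 (1S,3R,3aS,8R,8aS)-1-(tert-butyldimethylsilyloxy)-3a-hydroxy-6,8a-dimethyl-3-(propan-2-yl)-1,2,3,3a,4,5,8,8a-octahydroazulen-8-yl 4-methoxybenzoate
Conditions: DMAP (cat.), Et3N, CH2Cl2, 0 → 40 °C
Reagents that add atoms: none
Why: DMAP-catalysed acylation esterifies the secondary allylic C8 hydroxyl, while the tertiary C3a hydroxyl at the ring fusion is too hindered to react.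

Step 16
Reactants: 24 (1S,3R,3aS,8R,8aS)-1-(tert-butyldimethylsilyloxy)-3a-hydroxy-6,8a-dimethyl-3-(propan-2-yl)-1,2,3,3a,4,5,8,8a-octahydroazulen-8-yl 4-methoxybenzoate
Product: 25 (1S,3R,3aS,8R,8aR)-1,3a-dihydroxy-6,8a-dimethyl-3-(propan-2-yl)-1,2,3,3a,4,5,8,8a-octahydroazulen-8-yl 4-methoxybenzoate
Conditions: HF·pyridine, pyridine, THF, 0 °C → rt
Reagents that add atoms: none
Why: Fluoride cleavage of the silyl ether under buffered acidic conditions avoids the alkoxide that could shift the ester from O8 to the neighbouring O1.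

Step 17
Reactants: 25 (1S,3R,3aS,8R,8aR)-1,3a-dihydroxy-6,8a-dimethyl-3-(propan-2-yl)-1,2,3,3a,4,5,8,8a-octahydroazulen-8-yl 4-methoxybenzoate
Product: 26 (3R,3aS,8R,8aR)-3a-hydroxy-6,8a-dimethyl-1-oxo-3-(propan-2-yl)-1,2,3,3a,4,5,8,8a-octahydroazulen-8-yl 4-methoxybenzoate
Conditions: Dess–Martin periodinane, NaHCO3, CH2Cl2, 0 °C → rt
Reagents that add atoms: none
Why: Buffered Dess–Martin oxidation turns the C1 alcohol into the cyclopentanone without base that could open the resulting β-hydroxy ketone by retro-aldol, and leaves C3, C3a, C8 and C8a as set.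

**Compound list**
1 | (4S)-4-benzyl-3-propanoyl-1,3-oxazolidin-2-one | CCC(=O)N1C(=O)OC[C@@H]1Cc1ccccc1 | starting material
2 | 4-methylpent-4-enal | C=C(C)CCC=O | starting material
3 | (4S)-4-benzyl-3-[(1Z)-1-(dibutylboranyloxy)prop-1-en-1-yl]-1,3-oxazolidin-2-one | C/C=C(\OB(CCCC)CCCC)N1C(=O)OC[C@@H]1Cc1ccccc1 | intermediate
4 | (4S)-4-benzyl-3-[(2S,3R)-3-hydroxy-2,6-dimethylhept-6-enoyl]-1,3-oxazolidin-2-one | C=C(C)CC[C@@H](O)[C@H](C)C(=O)N1C(=O)OC[C@@H]1Cc1ccccc1 | intermediate
5 | (2S,3R)-3-hydroxy-N-methoxy-N,2,6-trimethylhept-6-enamide | C=C(C)CC[C@@H](O)[C@H](C)C(=O)N(C)OC | intermediate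
6 | (2S,3R)-N-methoxy-N,2,6-trimethyl-3-(triethylsilyloxy)hept-6-enamide | C=C(C)CC[C@@H](O[Si](CC)(CC)CC)[C@H](C)C(=O)N(C)OC | intermediate
7 | bromomagnesium (4S,5R)-3-[methoxy(methyl)amino]-4,8-dimethyl-5-(triethylsilyloxy)nona-1,8-dien-3-olate | C=C(C)CC[C@@H](O[Si](CC)(CC)CC)[C@H](C)C(O[Mg]Br)(C=C)N(C)OC | intermediate
8 | (4S,5R)-4,8-dimethyl-5-(triethylsilyloxy)nona-1,8-dien-3-one | C=C(C)CC[C@@H](O[Si](CC)(CC)CC)[C@H](C)C(=O)C=C | intermediate
9 | (6R,7S)-3,7-dimethyl-6-(triethylsilyloxy)cyclohept-2-en-1-one | CC1=CC(=O)[C@@H](C)[C@H](O[Si](CC)(CC)CC)CC1 | intermediate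
10 | lithium (7R)-1,4-dimethyl-7-(triethylsilyloxy)cyclohepta-1,3-dien-2-olate | CC1=CC(O[Li])=C(C)[C@H](O[Si](CC)(CC)CC)CC1 | intermediate
11 | (7R)-1,4-dimethyl-7-(triethylsilyloxy)-2-(trimethylsilyloxy)cyclohepta-1,3-diene | CC1=CC(O[Si](C)(C)C)=C(C)[C@H](O[Si](CC)(CC)CC)CC1 | intermediate
12 | 4-methylpent-3-en-1-ol | CC(C)=CCCO | starting material
13 | 4-methylpent-3-enal | CC(C)=CCC=O | intermediate
14 | (6R,7S)-7-[(1S)-1-hydroxy-4-methylpent-3-en-1-yl]-3,7-dimethyl-6-(triethylsilyloxy)cyclohept-2-en-1-one | CC(C)=CC[C@H](O)[C@]1(C)C(=O)C=C(C)CC[C@H]1O[Si](CC)(CC)CC | intermediate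
15 | (6R,7R)-7-[(1S)-1-(tert-butyldimethylsilyloxy)-4-methylpent-3-en-1-yl]-3,7-dimethyl-6-(triethylsilyloxy)cyclohept-2-en-1-one | CC(C)=CC[C@H](O[Si](C)(C)C(C)(C)C)[C@]1(C)C(=O)C=C(C)CC[C@H]1O[Si](CC)(CC)CC | intermediate
16 | (6R,7R)-7-[(1S)-1-(tert-butyldimethylsilyloxy)-4-methylpent-3-en-1-yl]-6-hydroxy-3,7-dimethylcyclohept-2-en-1-one | CC(C)=CC[C@H](O[Si](C)(C)C(C)(C)C)[C@]1(C)C(=O)C=C(C)CC[C@H]1O | intermediate
17 | (2S)-2-[(1S)-1-(tert-butyldimethylsilyloxy)-4-methylpent-3-en-1-yl]-2,5-dimethylcyclohept-4-ene-1,3-dione | CC(C)=CC[C@H](O[Si](C)(C)C(C)(C)C)[C@]1(C)C(=O)C=C(C)CCC1=O | intermediate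
18 | chloro(methyl)aluminium alkoxide (at O3a) of compound 19 | O=C1C=C(C)CC[C@]2(O[Al](C)Cl)[C@@H](C(C)=C)C[C@H](O[Si](C)(C)C(C)(C)C)[C@]12C | intermediate
19 | (1S,3R,3aS,8aS)-1-(tert-butyldimethylsilyloxy)-3a-hydroxy-6,8a-dimethyl-3-(prop-1-en-2-yl)-2,3,3a,4,5,8a-hexahydroazulen-8(1H)-one | O=C1C=C(C)CC[C@]2(O)[C@@H](C(C)=C)C[C@H](O[Si](C)(C)C(C)(C)C)[C@]12C | intermediate
20 | (1S,3R,3aS,8aS)-1-(tert-butyldimethylsilyloxy)-3a-hydroxy-6,8a-dimethyl-3-(propan-2-yl)-2,3,3a,4,5,8a-hexahydroazulen-8(1H)-one | O=C1C=C(C)CC[C@]2(O)[C@@H](C(C)C)C[C@H](O[Si](C)(C)C(C)(C)C)[C@]12C | intermediate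
21 | tetramethylammonium diacetoxy(hydrido)borate ester (at O3a) of compound 20 | O=C1C=C(C)CC[C@]2(O[BH-](OC(C)=O)OC(C)=O)[C@@H](C(C)C)C[C@H](O[Si](C)(C)C(C)(C)C)[C@]12C.C[N+](C)(C)C | intermediate
22 | (1S,3R,3aS,8R,8aS)-1-(tert-butyldimethylsilyloxy)-6,8a-dimethyl-3-(propan-2-yl)-1,2,3,3a,4,5,8,8a-octahydroazulene-3a,8-diol | O[C@@H]1C=C(C)CC[C@]2(O)[C@@H](C(C)C)C[C@H](O[Si](C)(C)C(C)(C)C)[C@]12C | intermediate
23 | 4-methoxybenzoyl chloride | COc1ccc(cc1)C(Cl)=O | starting material
24 | (1S,3R,3aS,8R,8aS)-1-(tert-butyldimethylsilyloxy)-3a-hydroxy-6,8a-dimethyl-3-(propan-2-yl)-1,2,3,3a,4,5,8,8a-octahydroazulen-8-yl 4-methoxybenzoate | COc1ccc(C(=O)O[C@@H]2C=C(C)CC[C@]3(O)[C@@H](C(C)C)C[C@H](O[Si](C)(C)C(C)(C)C)[C@]23C)cc1 | intermediate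
25 | (1S,3R,3aS,8R,8aR)-1,3a-dihydroxy-6,8a-dimethyl-3-(propan-2-yl)-1,2,3,3a,4,5,8,8a-octahydroazulen-8-yl 4-methoxybenzoate | COc1ccc(C(=O)O[C@@H]2C=C(C)CC[C@]3(O)[C@@H](C(C)C)C[C@H](O)[C@]23C)cc1 | intermediate
26 | (3R,3aS,8R,8aR)-3a-hydroxy-6,8a-dimethyl-1-oxo-3-(propan-2-yl)-1,2,3,3a,4,5,8,8a-octahydroazulen-8-yl 4-methoxybenzoate | COc1ccc(C(=O)O[C@@H]2C=C(C)CC[C@]3(O)[C@@H](C(C)C)CC(=O)[C@]23C)cc1 | target

**Step count**
Total: 17 steps. Longest linear sequence: 16 steps (steps 1–6 and 8–17).

**Steps most likely to fail**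

1. Step 12 (key step). What may go wrong: the Lewis acid may direct attack to the conjugated C8 carbonyl; the closure may turn stepwise, with the tertiary cation captured by chloride or methyl; or the aluminium alkoxide may open by retro-aldol. Fallback, setting out from 17 and coming back at 19: catalytic SeO2 with tBuOOH oxidises the E-methyl of the electron-rich prenyl olefin to the allylic alcohol (2S)-2-[(1S,3E)-1-(tert-butyldimethylsilyloxy)-5-hydroxy-4-methylpent-3-en-1-yl]-2,5-dimethylcyclohept-4-ene-1,3-dione F1. Appel bromination (CBr4, PPh3) gives the allylic bromide (2S)-2-[(1S,3E)-5-bromo-1-(tert-butyldimethylsilyloxy)-4-methylpent-3-en-1-yl]-2,5-dimethylcyclohept-4-ene-1,3-dione F2. CrCl2 in THF then closes the ring by intramolecular Nozaki–Hiyama allylation: the allylchromium species adds through its more substituted γ-carbon (the former prenyl CH) to the C3a ketone in a closed six-membered transition state, which forms C3–C3a and the isopropenyl group of 19.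

2. Step 8. What may go wrong: under BF3 the β,γ-unsaturated aldehyde may slip into conjugation or oligomerise through its electron-rich olefin faster than the hindered tetrasubstituted enol ether carbon captures it. Fallback, setting out from 11 and coming back at 14: the same BF3·OEt2-mediated addition is run with the isomeric aldehyde 2, whose double bond cannot move into conjugation, to give (6R,7S)-7-[(1S)-1-hydroxy-4-methylpent-4-en-1-yl]-3,7-dimethyl-6-(triethylsilyloxy)cyclohept-2-en-1-one F3. A cobalt-hydride-catalysed one-position olefin transposition (Co(salen)Cl, PhSiH3 cat., benzene, rt) then moves the terminal 1,1-disubstituted olefin into the trisubstituted position and gives 14.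

3. Step 14. What may go wrong: the tertiary hydroxyl may exchange onto boron too slowly, so that the hindered conjugated ketone is either not reduced or is attacked from outside on the other face, giving the C8 epimer. Fallback, from 20 directly to 22 with no new compound: reagent-controlled Corey–Bakshi–Shibata reduction with (S)-2-methyl-CBS-oxazaborolidine and catecholborane in toluene at −78 °C. The quaternary C8a is the large flank and the vinylic C7 the small flank of the carbonyl, which should deliver hydride to the face that gives the 8R alcohol.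

**Further compounds**
F1 | step 12 | (2S)-2-[(1S,3E)-1-(tert-butyldimethylsilyloxy)-5-hydroxy-4-methylpent-3-en-1-yl]-2,5-dimethylcyclohept-4-ene-1,3-dione | C/C(CO)=C\C[C@H](O[Si](C)(C)C(C)(C)C)[C@]1(C)C(=O)C=C(C)CCC1=O
F2 | step 12 | (2S)-2-[(1S,3E)-5-bromo-1-(tert-butyldimethylsilyloxy)-4-methylpent-3-en-1-yl]-2,5-dimethylcyclohept-4-ene-1,3-dione | C/C(CBr)=C\C[C@H](O[Si](C)(C)C(C)(C)C)[C@]1(C)C(=O)C=C(C)CCC1=O
F3 | step 8 | (6R,7S)-7-[(1S)-1-hydroxy-4-methylpent-4-en-1-yl]-3,7-dimethyl-6-(triethylsilyloxy)cyclohept-2-en-1-one | C=C(C)CC[C@H](O)[C@]1(C)C(=O)C=C(C)CC[C@H]1O[Si](CC)(CC)CC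
F0 | step 14 | none | none
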